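Retrosynthesis: the spiro carbon is excised first by cutting both oxane bonds O–C(spiro) and C(spiro)–CH(methine). Rings A and B leave as 4-methoxy-2,2'-bipyrrole, and the oxane shrinks to an oxolane whose C-2 (the methine carbon, at ketone level) carries pyrrole ring C. The next cuts are the ansa chain (C=C, metathesis), the ring C–C(ketal) bond (lithiopyrrole + lactone) and the Cα–allyl bond.
Enabling feature: the oxane sequence O–C(spiro)–CH runs from the ring oxygen through C-2 of ring B, the most nucleophilic α-carbon of a 3-methoxypyrrole, to a carbon that bears pyrrole ring C. Without the spiro carbon, the five atoms O, CH(CH3), CH2, CH, C are the ring of γ-valerolactone. Their O–C bond is flanked by an oxygen lone pair and the ring C nitrogen and ionises reversibly, so the α-carbon of ring B can be inserted into it.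
Forward order: the oxolane is bought as the lactone. Ring C is attached and a temporary oxazolone ring is closed on the lactol oxygen. The twelve-membered ansa ring follows by metathesis and hydrogenation. In the last step rings A/B arrive, the oxazolone leaves as CO2 and the oxolane grows to the spiro oxane.
Stereochemistry: the C–CH3 centre comes from (S)-γ-valerolactone. The chain-bearing centre is set by anti alkylation of its enolate. The methine and spiro centres are set in the key step under thermodynamic control (trans-diequatorial bridge, anomeric effect).

Key step: step 9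

Assumption: the ketal carbon of 13–16 is drawn with ring C trans to the side chain, as expected for attack anti to the allyl group; this centre becomes planar in step 9, so its configuration has no consequence, and alkene 15 carries no E/Z descriptor because step 7 removes it.

Step 1
Reactants: 1 (S)-γ-valerolactone; 2 allyl bromide
Product: 4 (3S,5S)-3-allyl-5-methyloxolan-2-one, via lithium enolate 3 (not isolated)
Conditions: LiN(iPr)2, THF, −78 °C; then 2, −78 → −40 °C
Reagents that add atoms: none
Why: Kinetic alkylation of a γ-substituted butyrolactone lithium enolate, in which allyl bromide approaches the face anti to the C-5 methyl group, so the new C-3 centre is set trans, (3S), by 1,3-induction from the purchased (5S) centre.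

Step 2
Reactants: 5 pyrrole; 6 hex-5-enoyl chloride
Product: 8 1-(1H-pyrrol-2-yl)hex-5-en-1-one, via pyrrolylmagnesium bromide 7 (not isolated)
Conditions: EtMgBr, Et2O, 0 °C → reflux; then 6, toluene, 0 °C
Reagents that add atoms: none
Why: C-Acylation of a pyrrolylmagnesium halide, which reacts with acid chlorides at C-2, and the 2-acylpyrrole formed is deactivated towards a second acylation.

Step 3
Reactants: 8 1-(1H-pyrrol-2-yl)hex-5-en-1-one
Product: 10 2-(hex-5-en-1-yl)-1H-pyrrole, via pyrrolyl carbinol 9 (not isolated)
Conditions: NaBH4 (excess), i-PrOH, reflux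
Reagents that add atoms: none
Why: Reductive deoxygenation of a 2-acylpyrrole, in which carbinol 9 loses its oxygen as borate to an azafulvene that takes up a second hydride, while the isolated terminal alkene is inert to borohydride.

Step 4
Reactants: 10 2-(hex-5-en-1-yl)-1H-pyrrole
Product: 11 tert-butyl 2-(hex-5-en-1-yl)pyrrole-1-carboxylate
Conditions: Boc2O, DMAP (cat.), MeCN, rt
Reagents that add atoms: di-tert-butyl dicarbonate CC(C)(C)OC(=O)OC(=O)OC(C)(C)C
Why: DMAP-catalysed N-acylation of a pyrrole, giving the carbamate that directs the α-lithiation and supplies the carbonyl of the temporary ring in step 5.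

Step 5
Reactants: 11 tert-butyl 2-(hex-5-en-1-yl)pyrrole-1-carboxylate; 4 (3S,5S)-3-allyl-5-methyloxolan-2-one
Product: 14 spiro ketal carbamate diene, via 5-lithiopyrrole 12 (not isolated), via lithium lactolate 13 (not isolated)
Conditions: LiN(iPr)2, THF, −78 °C; then 4, −78 °C; warm to 0 °C; aq NH4Cl
Reagents that add atoms: none
Why: Proposed new method: LiN(iPr)2 removes the only free α-proton next to the N-Boc group (known directed α-lithiation) and 12 adds once to the lactone carbonyl anti to the allyl group (known aryllithium-to-lactone addition); the new element is that lactolate 13, whose oxygen lies within five-ring reach of the Boc carbonyl, should close by 5-exo-trig acyl substitution with loss of LiOtBu faster than it opens to the keto alkoxide, giving a pseudo-ester-type spiro ketal carbamate that freezes the oxolane ring and removes the enolisable ketone; the closest known reaction type is the cyclisation of alkoxides from 2-lithio-N-Boc-pyrroles and aldehydes or ketones to pyrrolo[1,2-c]oxazol-3-ones, and the stability model is the 3-alkoxyphthalide pseudo-ester.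

Step 6
Reactants: 14 spiro ketal carbamate diene
Product: 15 unsaturated ansa-bridged spiro ketal carbamate
Conditions: second-generation Grubbs catalyst RuCl2(=CHPh)(PCy3)(H2IMes) (10 mol %), CH2Cl2 (1 mM), reflux
Reagents that add atoms: none
Why: Ring-closing olefin metathesis of two unhindered terminal alkenes at high dilution, helped by the sp3 ketal carbon that holds the allyl arm out of the plane of the flat pyrrolo-oxazolone so that the chain can pass over one face of ring C, and driven by loss of ethene.

Step 7
Reactants: 15 unsaturated ansa-bridged spiro ketal carbamate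
Product: 16 saturated ansa-bridged spiro ketal carbamate
Conditions: H2 (1 atm), 5% Pd/C, EtOAc, rt
Reagents that add atoms: none
Why: Heterogeneous hydrogenation of a 1,2-disubstituted alkene, under which the N-acylated pyrrole and the ketal carbamate should stay untouched at one atmosphere in a neutral solvent.

Step 8
Reactants: 17 4-methoxy-1,5-dihydro-2H-pyrrol-2-one; 5 pyrrole
Product: 19 4-methoxy-1H,1'H-2,2'-bipyrrole, via iminium triflate 18 (not isolated)
Conditions: Tf2O, CH2Cl2, 0 °C; then 5 (excess), 0 °C → rt; aq NaHCO3
Reagents that add atoms: none
Why: Vilsmeier–Haack-type condensation, in which Tf2O turns the lactam into iminium triflate 18, pyrrole attacks it through its α-carbon, and loss of triflic acid with tautomerisation of the ring CH2 gives the aromatic bipyrrole.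

Step 9
Reactants: 16 saturated ansa-bridged spiro ketal carbamate; 19 4-methoxy-1H,1'H-2,2'-bipyrrole
Product: 24 premarineosin A, via oxolanylium salt 20 (not isolated), via dipyrrolyl oxolane 21 (not isolated), via hydroxy prodiginine 22 (not isolated), via ring B cation 23 (not isolated)
Conditions: 19 (1.5 equiv), CF3CO2H (3 equiv), CH2Cl2 (0.02 M), Ar, dark, −40 → 23 °C; then aq NaHCO3
Reagents that add atoms: none
Why: Proposed new method: CF3CO2H protonates the carbamate carbonyl of 16, the ketal C–O(carbamate) bond ionises with the help of the oxolane oxygen, the pyrrole-N-carboxylic acid loses CO2, and the oxolan-2-ylium ion 20 (an O-alkylated 2-acylpyrrole) is attacked by C-5 of 19 to give 21, whose oxolane C–O bond ionises under the push of two pyrroles to the ring-opened hydroxy prodiginine 22. Because the nine-atom bridge cannot hold ring C, the bridge carbon and ring B coplanar, the twisted chromophore of 22 should be reprotonated at the bridge carbon to cation 23, in which C-2 of ring B is electrophilic (charge shared through N-1 and C-5 by ring A and by the methoxy group), and the secondary hydroxyl closes the oxane on this carbon in a 6-exo-trig mode, so that in sum the α-carbon of ring B is inserted into the O–C bond of the five-membered ring. The closest known reaction types are the acid- or POCl3-promoted condensation of 2-acylpyrroles with α-free pyrroles to meso-substituted dipyrrins and the acid-catalysed spiroketalisation of hydroxy ketones and hydroxy imines, and the final C–O closure copies the capture of oxidised ring B by the side-chain hydroxyl in the presumed biosynthesis. Both new stereocentres form reversibly (24, 23 and 22 interconvert under acid) and are therefore controlled by the two fixed centres of the former lactone: the methine carbon should take the (S) configuration that puts ring C and the chain trans-diequatorial on the oxane chair, and the spiro carbon the (R) configuration with N axial (anomeric effect) and the bulkier C(OCH3) carbon equatorial. The step needs site selectivity in 19, secured by the methoxy group that makes the adjacent free α-carbon the most nucleophilic position while both α-carbons of ring C are blocked, and it needs retention at the chain-bearing centre, secured by the ketal carbamate (no enolisable ketone before the event), the low temperature, the non-basic medium and the excess of 19, so that capture of 20 outruns loss of its α-proton.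

Compound list
1 | (S)-γ-valerolactone, (5S)-5-methyloxolan-2-one | C[C@H]1CCC(=O)O1 | starting material
2 | allyl bromide | C=CCBr | starting material
3 | lithium enolate of 1 | C[C@H]1CC=C([O-])O1.[Li+] | intermediate
4 | (3S,5S)-3-allyl-5-methyloxolan-2-one (allyl trans to methyl) | O=C1O[C@@H](C)C[C@@H]1CC=C | intermediate
5 | pyrrole | c1cc[nH]c1 | starting material
6 | hex-5-enoyl chloride | C=CCCCC(=O)Cl | starting material
7 | pyrrol-1-ylmagnesium bromide | Br[Mg]n1cccc1 | intermediate
8 | 1-(1H-pyrrol-2-yl)hex-5-en-1-one | C=CCCCC(=O)c1ccc[nH]1 | intermediate
9 | 1-(1H-pyrrol-2-yl)hex-5-en-1-ol | C=CCCCC(O)c1ccc[nH]1 | intermediate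
10 | 2-(hex-5-en-1-yl)-1H-pyrrole | C=CCCCCc1ccc[nH]1 | intermediate
11 | tert-butyl 2-(hex-5-en-1-yl)pyrrole-1-carboxylate | C=CCCCCc1cccn1C(=O)OC(C)(C)C | intermediate
12 | tert-butyl 2-(hex-5-en-1-yl)-5-lithiopyrrole-1-carboxylate | [Li]c1ccc(CCCCC=C)n1C(=O)OC(C)(C)C | intermediate
13 | lithium lactolate: 2-oxido-oxolane carrying the N-Boc-5-hexenylpyrrol-2-yl group at C-2 (trans to allyl), (3S)-allyl, (5S)-methyl | [Li+].[O-][C@@]1(O[C@@H](C)C[C@@H]1CC=C)c1ccc(CCCCC=C)n1C(=O)OC(C)(C)C | intermediate
14 | spiro[oxolane-2,1'-pyrrolo[1,2-c]oxazol]-3'-one with (3S)-allyl, (5S)-methyl and 5'-(hex-5-enyl); ketal carbon (R), pyrrole carbon trans to allyl | O=C1O[C@@]2(O[C@@H](C)C[C@@H]2CC=C)c2ccc(CCCCC=C)n12 | intermediate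
15 | the same spiro ketal carbamate with oxolane C-3 and pyrrole C-5' joined by CH2CH=CH(CH2)4 (twelve-membered ansa ring, E/Z mixture) | O=C1O[C@]23O[C@@H](C)C[C@@H]2CC=CCCCCc2ccc3n12 | intermediate
16 | the same spiro ketal carbamate with a saturated (CH2)7 bridge from oxolane C-3 to pyrrole C-5'; (3S), (5S)-methyl | O=C1O[C@]23O[C@@H](C)C[C@@H]2CCCCCCCc2ccc3n12 | intermediate
17 | 4-methoxy-1,5-dihydro-2H-pyrrol-2-one (4-methoxy-3-pyrrolin-2-one) | COC1=CC(=O)NC1 | starting material
18 | 3-methoxy-5-(triflyloxy)-2H-pyrrol-1-ium triflate | COC1=CC(OS(=O)(=O)C(F)(F)F)=[NH+]C1.[O-]S(=O)(=O)C(F)(F)F | intermediate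
19 | 4-methoxy-1H,1'H-2,2'-bipyrrole | COc1c[nH]c(-c2ccc[nH]2)c1 | intermediate
20 | ansa-bridged 2-(1H-pyrrol-2-yl)oxolan-2-ylium trifluoroacetate, (3S), (5S)-methyl | C[C@H]1C[C@@H]2CCCCCCCc3ccc([nH]3)C2=[O+]1.[O-]C(=O)C(F)(F)F | intermediate
21 | ansa-bridged oxolane carrying at C-2 both ring C and the 3-methoxy-5-(pyrrol-2-yl)pyrrol-2-yl group | COc1cc(-c2ccc[nH]2)[nH]c1C13O[C@@H](C)C[C@@H]1CCCCCCCc1ccc3[nH]1 | intermediate
22 | ansa-bridged prodiginine, bridge carbon sp2, with (S)-configured chain carbon bearing a (2S)-2-hydroxypropyl group (free base drawn; present as its trifluoroacetate) | COC1=CC(c2ccc[nH]2)=NC1=C1[C@H](C[C@H](C)O)CCCCCCCc2ccc1[nH]2 | intermediate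
23 | C-protonated tautomer of 22: (S)-methine, cationic ring B/ring A unit, free hydroxyl, trifluoroacetate | C[C@H](O)C[C@@H]1CCCCCCCc2ccc([nH]2)[C@H]1C1=NC(=C2C=CC=[NH+]2)C=C1OC.[O-]C(=O)C(F)(F)F | intermediate
24 | premarineosin A: spiro (R), C–CH3 (S), chain carbon (S), methine (S) | COC1=CC(c2ccc[nH]2)=N[C@]12O[C@@H](C)C[C@@H]1CCCCCCCc3ccc([nH]3)[C@H]12 | target

Total step count: 9. Longest linear sequence: 7 steps (2, 3, 4, 5, 6, 7, 9).

Steps most likely to fail

Step 9 (bears the label). Three processes could defeat it:
- loss of the α-proton from the oxolanylium ion, giving epimerisation of the chain-bearing centre through the dihydrofuran;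
- acid-induced oligomerisation of the bipyrrole before the hindered C–C bond forms;
- poor control of the methine and spiro configuration.

The fallback lowers the oxidation level, so that the C–C bond forms at a less hindered secondary azafulvenium ion, and brings the oxidation in afterwards. It sets out from 16 and comes back at 22. Ionic reduction of the ketal (Et3SiH, BF3·OEt2, CH2Cl2, −78 °C), the reaction used to turn aryl lactol ketals into C-aryl cyclic ethers, would give with loss of CO2 the ansa-bridged 2-(pyrrol-2-yl)oxolane F1. Catalytic InCl3 or CF3CO2H with 19 would open its activated C–O bond, as in the standard synthesis of dipyrromethanes from pyrrolyl carbinol derivatives, to the hydroxy dipyrromethane F2. DDQ in CH2Cl2, the standard dehydrogenation of dipyrromethanes to dipyrrins, would give 22. From there closure to 24 follows as in step 9.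

Step 5 (bears the label). The lactolate may collapse to the open keto alkoxide before it reaches the Boc carbonyl. Boc migration, a second addition, or reopening of the carbamate by tert-butoxide could follow. The fallback gives up the temporary ring and carries the open hydroxy ketone. It sets out from 11 and 4 and comes back at 20.
- The same lithiation and addition, quenched with AcOH at −78 °C, would give the N-Boc hydroxy ketone diene F3.
- K2CO3 in MeOH would remove the Boc group, which is labile on a 2-acylpyrrole, to give the NH hydroxy ketone diene F4.
- Ring-closing metathesis with RuCl2(=CHPh)(PCy3)(H2IMes) would give the unsaturated macrocyclic hydroxy ketone F5.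
- H2 over Pd/C would give the saturated macrocyclic hydroxy ketone F6.
- Under the acid of step 9, F6 would close to its five-membered lactol and lose water to 20.

Step 6. Intermolecular metathesis to oligomers may compete with closure of the strained twelve-membered ring. Alkene migration may lead to ring-contracted products. The fallback closes the ring by C(sp2)–C(sp3) cross-coupling at the pyrrole end instead of inside the chain, and no alkene remains to be reduced. It sets out from 1 and comes back at 16.
- The enolate of 1 (LiN(iPr)2, THF/DMPU) alkylated with 7-iodohept-1-ene would give the trans lactone F7.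
- Commercial tert-butyl pyrrole-1-carboxylate, lithiated and added to F7 as in step 5, would give the spiro ketal carbamate F8.
- NBS in THF at −78 °C would brominate the free α-carbon to give the bromide F9.
- 9-BBN would hydroborate the terminal alkene to the borane F10.
- PdCl2(dppf), AsPh3 and Cs2CO3 in DMF/THF at high dilution (intramolecular B-alkyl Suzuki–Miyaura coupling) would close the (CH2)7 bridge to 16.

Further compounds
F1 | step 9 | ansa-bridged 2-(1H-pyrrol-2-yl)oxolane, (3S), (5S)-methyl, C-2 epimers | C[C@H]1C[C@@H]2CCCCCCCc3ccc([nH]3)C2O1
F2 | step 9 | ansa-bridged hydroxy dipyrromethane | COc1cc(-c2ccc[nH]2)[nH]c1C1[C@H](C[C@H](C)O)CCCCCCCc2ccc1[nH]2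
F3 | step 5 | tert-butyl 2-(hex-5-enyl)-5-[(2S)-2-((2S)-2-hydroxypropyl)pent-4-enoyl]pyrrole-1-carboxylate | C=CCCCCc1ccc(n1C(=O)OC(C)(C)C)C(=O)[C@@H](CC=C)C[C@H](C)O
F4 | step 5 | NH hydroxy ketone diene | C=CCCCCc1ccc([nH]1)C(=O)[C@@H](CC=C)C[C@H](C)O
F5 | step 5 | unsaturated macrocyclic hydroxy ketone | O=C1[C@H](C[C@H](C)O)CC=CCCCCc2ccc1[nH]2
F6 | step 5 | saturated macrocyclic hydroxy ketone | O=C1[C@H](C[C@H](C)O)CCCCCCCc2ccc1[nH]2
F7 | step 6 | (3S,5S)-3-(hept-6-enyl)-5-methyloxolan-2-one | O=C1O[C@@H](C)C[C@@H]1CCCCCC=C
F8 | step 6 | spiro ketal carbamate with hept-6-enyl arm and free pyrrole α-carbon | O=C1O[C@@]2(O[C@@H](C)C[C@@H]2CCCCCC=C)c2cccn12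
F9 | step 6 | 5'-bromo derivative of F8 | O=C1O[C@@]2(O[C@@H](C)C[C@@H]2CCCCCC=C)c2ccc(Br)n12
F10 | step 6 | B-alkyl-9-BBN adduct of F9 | O=C1O[C@@]2(O[C@@H](C)C[C@@H]2CCCCCCCB2C3CCCC2CCC3)c2ccc(Br)n12
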